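**Plan**
- Retrosynthesis: the 7‑O protecting group and the second C=O of the benzil go back to an aryl benzyl ketone; then the 5‑O–CH3 bond; then the C3=C4 and O1–C2 bonds of the pyran ring are cut together, back to a salicylaldehyde plus 3‑methylbut‑2‑enal (a formyl group on C3 serves as helper); last, the aryl–acyl bond, back to 2,4,6‑trihydroxybenzaldehyde and (4‑methoxyphenyl)acetyl chloride.
- Forward: acylation of the mirror‑symmetric aldehyde (only one regioisomer possible), annulation of the pyran ring onto the finished arene, decarbonylation of the helper, then MOM on the less hindered 7‑OH, methylation of 5‑OH, oxidation of CH2 to the 1,2‑diketone, release of 7‑OH.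
- Enabling feature: C4 of the chromene is an sp2 CH on arene carbon C4a, and the ring oxygen O1 sits on the neighbouring carbon C8a. O1–C8a–C4a–C4 is therefore a salicylaldehyde at the correct oxidation level, and C2(CH3)2–C3 are the β‑ and α‑carbons of an enal. O1 is para to the ketone and is the only phenol ortho to the aldehyde that is not wedged between two carbonyl groups.
- Stereochemistry: the target has no stereocentre; the two sp3 centres of the aldol intermediate vanish on dehydration, and the ring fixes the C3=C4 geometry.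

Key step: step 2

Remark: compounds 1, 2 and 4 are taken as purchasable; chromene numbering (O1, C2, C3, C4, C4a, C5–C8, C8a) is used for all bicyclic compounds, benzaldehyde numbering for 3.

**Step 1**
Reactants: 1 2,4,6‑trihydroxybenzaldehyde; 2 (4‑methoxyphenyl)acetyl chloride
Product: 3 2,4,6‑trihydroxy‑3‑[(4‑methoxyphenyl)acetyl]benzaldehyde
Conditions: TiCl4 (3 equiv), CH2Cl2, 0 °C to rt; then dilute aq. HCl
Reagents that add atoms: none
Why: Friedel–Crafts C‑acylation of a monoacylphloroglucinol to a 2,4‑diacylphloroglucinol; the two free ring positions of 1 are equivalent by symmetry, so a single regioisomer should form, and the chelated product is deactivated against further acylation.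

**Step 2**
Reactants: 3 2,4,6‑trihydroxy‑3‑[(4‑methoxyphenyl)acetyl]benzaldehyde; 4 3‑methylbut‑2‑enal
Product: 7 5,7‑dihydroxy‑6‑[(4‑methoxyphenyl)acetyl]‑2,2‑dimethyl‑2H‑chromene‑3‑carbaldehyde, via aryloxy aldehyde 5 (not isolated), via aldol adduct 6 (not isolated)
Conditions: 4 (3 equiv), K2CO3 (0.5 equiv), 1,4‑dioxane, 100 °C
Reagents that add atoms: none
Why: Carbonate generates the phenoxide of 3, whose C6 oxygen (ortho to the formyl group, para to the ketone) adds reversibly to the β‑carbon of 4 (oxa‑Michael) to give the aldehyde enolate of 5; its α‑carbon then attacks the neighbouring aryl aldehyde, forming the C3–C4 bond and closing the pyran ring (aldol 6), and E1cB loss of water gives the conjugated enal 7. The closest known reaction type is the base‑mediated domino oxa‑Michael/aldol condensation of salicylaldehydes with enals, 3‑methylbut‑2‑enal included, to 2H‑chromene‑3‑carbaldehydes. The one ring closed is the pyran ring, by a 6‑(enolexo)‑exo‑trig aldol addition followed by dehydration, the O1–C2 bond having been made just before in the same flask. No stereocentre is kept: the two centres of 6 (C3 and C4) are erased when the C3=C4 double bond forms. The step needs closure through the outer oxygen and not the central one, and O‑ rather than C‑attack; the reversible oxa‑Michael addition drains only adducts that can reach the aldehyde through a six‑membered transition state (the C4 hydroxyl, para to the formyl group, cannot), the central C2 hydroxyl is flanked by two acyl groups and hydrogen‑bonded to the ketone so that a tertiary ether there is sterically disfavoured, and the one free ring carbon is deactivated by two carbonyl groups under aprotic carbonate conditions.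

**Step 3**
Reactants: 7 5,7‑dihydroxy‑6‑[(4‑methoxyphenyl)acetyl]‑2,2‑dimethyl‑2H‑chromene‑3‑carbaldehyde
Product: 8 1‑(5,7‑dihydroxy‑2,2‑dimethyl‑2H‑chromen‑6‑yl)‑2‑(4‑methoxyphenyl)ethan‑1‑one
Conditions: [Rh(cod)Cl]2 (2.5 mol %), 1,3‑bis(diphenylphosphino)propane (10 mol %), diglyme, 160 °C, N2 sweep
Reagents that add atoms: none
Why: Tsuji–Wilkinson‑type decarbonylation of an α,β‑unsaturated aldehyde (oxidative addition of monovalent rhodium into the formyl C–H bond, CO extrusion, reductive elimination of C3–H) should remove the formyl helper without touching the ketone, the phenols or the ring alkene.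

**Step 4**
Reactants: 8 1‑(5,7‑dihydroxy‑2,2‑dimethyl‑2H‑chromen‑6‑yl)‑2‑(4‑methoxyphenyl)ethan‑1‑one
Product: 9 1‑[5‑hydroxy‑7‑(methoxymethoxy)‑2,2‑dimethyl‑2H‑chromen‑6‑yl]‑2‑(4‑methoxyphenyl)ethan‑1‑one
Conditions: MOMCl (1.1 equiv), iPr2NEt (1.5 equiv), CH2Cl2, 0 °C
Reagents that add atoms: chloromethyl methyl ether, COCCl
Why: Site‑selective O‑alkylation: the 7‑OH, flanked by a ring C–H, is less hindered than the 5‑OH (flanked by C4a and the acyl group), and once it is capped the remaining hydroxyl is locked in the chelate to the ketone, in line with the known preference for 7‑O‑alkylation of 6‑acyl‑5,7‑dihydroxychromenes.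

**Step 5**
Reactants: 9 1‑[5‑hydroxy‑7‑(methoxymethoxy)‑2,2‑dimethyl‑2H‑chromen‑6‑yl]‑2‑(4‑methoxyphenyl)ethan‑1‑one
Product: 10 1‑[5‑methoxy‑7‑(methoxymethoxy)‑2,2‑dimethyl‑2H‑chromen‑6‑yl]‑2‑(4‑methoxyphenyl)ethan‑1‑one
Conditions: MeI (3 equiv), K2CO3, acetone, reflux
Reagents that add atoms: iodomethane, CI
Why: Williamson methylation of the single remaining (chelated) phenol under forcing carbonate conditions; K2CO3 is too weak a base to C‑methylate the benzylic methylene to a significant extent, and the acetal and chromene are inert.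

**Step 6**
Reactants: 10 1‑[5‑methoxy‑7‑(methoxymethoxy)‑2,2‑dimethyl‑2H‑chromen‑6‑yl]‑2‑(4‑methoxyphenyl)ethan‑1‑one
Product: 11 1‑[5‑methoxy‑7‑(methoxymethoxy)‑2,2‑dimethyl‑2H‑chromen‑6‑yl]‑2‑(4‑methoxyphenyl)ethane‑1,2‑dione
Conditions: SeO2 (1.5 equiv), 1,4‑dioxane/H2O (50:1), 100 °C
Reagents that add atoms: selenium dioxide, O=[Se]=O
Why: Riley oxidation of the doubly activated methylene of an aryl benzyl ketone to the benzil; the chromene has no allylic C–H (C2 is quaternary) and no free phenol is present, and any partial loss of the acetal would lead directly to the target.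

**Step 7**
Reactants: 11 1‑[5‑methoxy‑7‑(methoxymethoxy)‑2,2‑dimethyl‑2H‑chromen‑6‑yl]‑2‑(4‑methoxyphenyl)ethane‑1,2‑dione
Product: 12 1‑(7‑hydroxy‑5‑methoxy‑2,2‑dimethyl‑2H‑chromen‑6‑yl)‑2‑(4‑methoxyphenyl)ethane‑1,2‑dione
Conditions: HCl (cat.), MeOH, 45 °C
Reagents that add atoms: none
Why: Acid‑catalysed acetal exchange should remove the methoxymethyl group while both methyl ethers, the 1,2‑diketone and the 2,2‑dimethylchromene survive mild acid, the freed 7‑OH ending chelated to the adjacent carbonyl.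

**Compound list**
1 | 2,4,6‑trihydroxybenzaldehyde | O=Cc1c(O)cc(O)cc1O | starting material
2 | (4‑methoxyphenyl)acetyl chloride | COc1ccc(CC(Cl)=O)cc1 | starting material
3 | 2,4,6‑trihydroxy‑3‑[(4‑methoxyphenyl)acetyl]benzaldehyde | O=Cc1c(O)cc(O)c(C(=O)Cc2ccc(OC)cc2)c1O | intermediate
4 | 3‑methylbut‑2‑enal | CC(C)=CC=O | starting material
5 | 2,4‑dihydroxy‑3‑[(4‑methoxyphenyl)acetyl]‑6‑[(2‑methyl‑4‑oxobutan‑2‑yl)oxy]benzaldehyde | CC(C)(CC=O)Oc1cc(O)c(C(=O)Cc2ccc(OC)cc2)c(O)c1C=O | intermediate (not isolated)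
6 | 4,5,7‑trihydroxy‑6‑[(4‑methoxyphenyl)acetyl]‑2,2‑dimethyl‑3,4‑dihydro‑2H‑chromene‑3‑carbaldehyde (racemic mixture of diastereomers) | CC1(C)Oc2cc(O)c(C(=O)Cc3ccc(OC)cc3)c(O)c2C(O)C1C=O | intermediate (not isolated)
7 | 5,7‑dihydroxy‑6‑[(4‑methoxyphenyl)acetyl]‑2,2‑dimethyl‑2H‑chromene‑3‑carbaldehyde | CC1(C)Oc2cc(O)c(C(=O)Cc3ccc(OC)cc3)c(O)c2C=C1C=O | intermediate
8 | 1‑(5,7‑dihydroxy‑2,2‑dimethyl‑2H‑chromen‑6‑yl)‑2‑(4‑methoxyphenyl)ethan‑1‑one | COc1ccc(CC(=O)c2c(O)cc3c(c2O)C=CC(C)(C)O3)cc1 | intermediate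
9 | 1‑[5‑hydroxy‑7‑(methoxymethoxy)‑2,2‑dimethyl‑2H‑chromen‑6‑yl]‑2‑(4‑methoxyphenyl)ethan‑1‑one | COCOc1cc2OC(C)(C)C=Cc2c(O)c1C(=O)Cc1ccc(OC)cc1 | intermediate
10 | 1‑[5‑methoxy‑7‑(methoxymethoxy)‑2,2‑dimethyl‑2H‑chromen‑6‑yl]‑2‑(4‑methoxyphenyl)ethan‑1‑one | COCOc1cc2OC(C)(C)C=Cc2c(OC)c1C(=O)Cc1ccc(OC)cc1 | intermediate
11 | 1‑[5‑methoxy‑7‑(methoxymethoxy)‑2,2‑dimethyl‑2H‑chromen‑6‑yl]‑2‑(4‑methoxyphenyl)ethane‑1,2‑dione | COCOc1cc2OC(C)(C)C=Cc2c(OC)c1C(=O)C(=O)c1ccc(OC)cc1 | intermediate
12 | 1‑(7‑hydroxy‑5‑methoxy‑2,2‑dimethyl‑2H‑chromen‑6‑yl)‑2‑(4‑methoxyphenyl)ethane‑1,2‑dione | COc1ccc(C(=O)C(=O)c2c(O)cc3c(c2OC)C=CC(C)(C)O3)cc1 | target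

Total step count: 7. Longest linear sequence: 7 steps (from 1).

**Steps most likely to fail**

Step 2. The free ring carbon between two hydroxyls may attack the enal carbonyl (the chromenylation path through carbon), the central hydroxyl may close the ring instead of the outer one, or the aldehyde may be too weak an electrophile once the substrate is a polyphenoxide. The fallback closes the same ring by olefin metathesis and sets out from 3. Wittig methylenation (Ph3PCH3Br, KOtBu in excess, THF) should give 1‑(3‑ethenyl‑2,4,6‑trihydroxyphenyl)‑2‑(4‑methoxyphenyl)ethan‑1‑one F1. The hydroxyl para to the ketone, the only one the ketone cannot chelate, is then etherified with tert‑butyl 2‑methylbut‑3‑en‑2‑yl carbonate and Pd(PPh3)4 (zerovalent palladium, THF, 0 °C) to 1‑{3‑ethenyl‑2,6‑dihydroxy‑4‑[(2‑methylbut‑3‑en‑2‑yl)oxy]phenyl}‑2‑(4‑methoxyphenyl)ethan‑1‑one F2. Ring‑closing metathesis with the second‑generation Grubbs catalyst (CH2Cl2, 40 °C) should give 8 directly, so the route is rejoined at 8 and step 3 is not needed.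

Step 4. Site selectivity between two hydroxyls that flank the same ketone may be poor, or both may be protected. The fallback differentiates the oxygens by symmetry before the arene is desymmetrised and sets out from 1. The hydroxyl para to the formyl group (the most acidic) is methoxymethylated (MOMCl 1 equiv, iPr2NEt, CH2Cl2, 0 °C) to the mirror‑symmetric 2,6‑dihydroxy‑4‑(methoxymethoxy)benzaldehyde F3. One of its equivalent hydroxyls is acylated with 2 (Et3N, CH2Cl2) to 2‑formyl‑3‑hydroxy‑5‑(methoxymethoxy)phenyl (4‑methoxyphenyl)acetate F4. A photo‑Fries rearrangement (254 nm, MeCN) moves the acyl group to carbon; ortho and para migration give the same compound, 2,6‑dihydroxy‑4‑(methoxymethoxy)‑3‑[(4‑methoxyphenyl)acetyl]benzaldehyde F5, under neutral conditions that spare the acetal. Annulation under the conditions of step 2 should give 5‑hydroxy‑7‑(methoxymethoxy)‑6‑[(4‑methoxyphenyl)acetyl]‑2,2‑dimethyl‑2H‑chromene‑3‑carbaldehyde F6, and decarbonylation under the conditions of step 3 rejoins the route at 9.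

Step 6. Over‑oxidation with C–C cleavage, attack of the selenium reagent on the electron‑rich styrenyl double bond, or uncontrolled loss of the acetal may occur. The fallback oxidises through the enolate and sets out from 10. Deprotonation with KN(SiMe3)2 (THF, −78 °C) and hydroxylation with 2‑(phenylsulfonyl)‑3‑phenyloxaziridine should give the racemic benzoin 2‑hydroxy‑1‑[5‑methoxy‑7‑(methoxymethoxy)‑2,2‑dimethyl‑2H‑chromen‑6‑yl]‑2‑(4‑methoxyphenyl)ethan‑1‑one F7. Oxidation with Dess–Martin periodinane (CH2Cl2, NaHCO3, rt) rejoins the route at 11.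

**Further compounds**
F1 | step 2 | 1‑(3‑ethenyl‑2,4,6‑trihydroxyphenyl)‑2‑(4‑methoxyphenyl)ethan‑1‑one | C=Cc1c(O)cc(O)c(C(=O)Cc2ccc(OC)cc2)c1O
F2 | step 2 | 1‑{3‑ethenyl‑2,6‑dihydroxy‑4‑[(2‑methylbut‑3‑en‑2‑yl)oxy]phenyl}‑2‑(4‑methoxyphenyl)ethan‑1‑one | C=Cc1c(OC(C)(C)C=C)cc(O)c(C(=O)Cc2ccc(OC)cc2)c1O
F3 | step 4 | 2,6‑dihydroxy‑4‑(methoxymethoxy)benzaldehyde | O=Cc1c(O)cc(OCOC)cc1O
F4 | step 4 | 2‑formyl‑3‑hydroxy‑5‑(methoxymethoxy)phenyl (4‑methoxyphenyl)acetate | O=Cc1c(O)cc(OCOC)cc1OC(=O)Cc1ccc(OC)cc1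
F5 | step 4 | 2,6‑dihydroxy‑4‑(methoxymethoxy)‑3‑[(4‑methoxyphenyl)acetyl]benzaldehyde | O=Cc1c(O)cc(OCOC)c(C(=O)Cc2ccc(OC)cc2)c1O
F6 | step 4 | 5‑hydroxy‑7‑(methoxymethoxy)‑6‑[(4‑methoxyphenyl)acetyl]‑2,2‑dimethyl‑2H‑chromene‑3‑carbaldehyde | CC1(C)Oc2cc(OCOC)c(C(=O)Cc3ccc(OC)cc3)c(O)c2C=C1C=O
F7 | step 6 | 2‑hydroxy‑1‑[5‑methoxy‑7‑(methoxymethoxy)‑2,2‑dimethyl‑2H‑chromen‑6‑yl]‑2‑(4‑methoxyphenyl)ethan‑1‑one (racemic) | COc1ccc(C(O)C(=O)c2c(OCOC)cc3c(c2OC)C=CC(C)(C)O3)cc1
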